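Late in a closed run the curve either stops or creeps, and these runs do both.

| setting | delta | gamma | north | east | south-west |
|---|---|---|---|---|---|
| free monomer | 0.079 M | 0.079 M | 0.079 M | 0.079 M (fed, over 10.0 d) | 0.079 M |
| transfer agent | 0.79 mM | 0.79 mM | 0.790 mM | 0.790 mM | 0.790 mM |
| initiator | 0.95 mM | 0.47 mM | 0.95 mM | 0.95 mM | 0.95 mM |
| remark | run made earlier | run made earlier | everything together in a closed stirred flask, run for 20 d | all but free monomer at the start; free monomer goes in evenly over 10.0 d, the run ends at 20 d | a single well-mixed tank run continuously and read at steady state, 20 d in it on average |
| time |  |  | 20 d | 20 d |  |

- delta (time / d: monomer in chains / %): 1.04: 37.5; 1.67: 47.5; 2.50: 55.8; 4.00: 63.3; 8.00: 70.0; 12.0: 73.2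
- gamma (time / d: monomer in chains / %): 0.417: 8.8; 1.25: 20.6; 2.00: 24.2; 3.00: 25.9; 5.00: 26.1; 6.00: 27.1

(readings scatter by 0.3 percentage points)

- order of the set-ups by the amount of monomer in chains at the outlet or at the end, in percent of the free monomer put in, highest first (north / east / south-west)
- amount of monomer in chains at the outlet or at the end, in percent of the free monomer put in, north
- amount of monomer in chains at the outlet or at the end, in percent of the free monomer put in, east
- amount of monomer in chains at the outlet or at the end, in percent of the free monomer put in, south-west

- the stated concentrations are those of everything mixed, before any reaction; amounts are the same in each set-up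
- the numbers in the tables scatter with a standard deviation of 0.3 percentage points
- reactions considered so far: free monomer + initiator -> living end + monomer in chains; free monomer + living end -> monomer in chains + living end; living end + transfer agent -> dead chain; living end + free monomer -> dead end
- the feed brings no volume worth counting
- the earlier runs were made in a closed, stirred flask

Why does gamma stop near 27.1 %? Its initiator stands below its transfer agent, so every living end can meet a transfer agent and become a dead chain, whereas delta leaves an excess of 0.160 mM of ends.

What ties the two consumptions together? Both the loss of transfer agent and the loss of free monomer have [living end] as a factor, so dividing the two rates removes it and the integral is closed: the logarithm of the fraction of transfer agent left equals s times the logarithm of the fraction of free monomer left, where s, the transfer exponent, is a selectivity factor.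

What is its value? If gamma's ends all become dead chains, its last reading gives s = 2.86.

And the weak spot? Ends lost to free monomer as dead ends would make that reading high, so I carry it as a reading.

What does it say of delta, and so of north? At 12.0 d, delta's reading of monomer in chains puts [transfer agent] below the excess for any s above 1.21, and my reading of s, though it may run high, stands well above that, so I expect north, charged as delta, to continue delta's creeping tail.

Does the lock hold in east? No: east starts with no free monomer, so ends meet transfer agent while little is built. I therefore place east under north, without a figure.

The forecast says north > east > south-west, with 76.2 %, 72.8 % and 69 %, on the ground that “Each surviving end therefore adds a fixed number of units”.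

The flask gives north > south-west > east, with 75.0 %, 62.2 % and 68.1 %.

    free monomer + initiator → living end + monomer in chains (k = 0.0420 M⁻¹ min⁻¹)
    free monomer + living end → monomer in chains + living end, rate k2*[living end]*[free monomer] (k = 0.790 M⁻¹ min⁻¹)
    living end + transfer agent → dead chain (kL = 1.90 M⁻¹ min⁻¹)
    living end + free monomer → dead end (k = 0.00250 M⁻¹ min⁻¹)

East lies 11 percentage points under the forecast. At 20.0 d its transfer agent stands at 0.90 %, which the closed lock pairs with 19.3 % free monomer, yet the flask holds twice that, 38 %. North's 3.6 % pairs with 31.3 % against its 25 %. A closed neighbour of north charged with 3.8 × 10⁻⁴ M of initiator, below its transfer agent, should stop like gamma, and s gives 20.5 % monomer in chains, where that flask ended at 20.5 %.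

The runs are simulated for substances that don't exist.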